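**Retrosynthetic overview**
1. Target ⇐ chlorite oxidation of the acrylic aldehyde; before that, the C–O bond at the isopropenyl methyl is made by late allylic C–H hydroxylation.
2. Ester C–O bond ⇐ site-selective acylation of a ring 1,3-diol, whose less hindered carbinol comes from thermodynamic ketyl reduction of a ketone.
3. Key bond: the ring C–OH between the two side chains, made by face-selective conjugate borylation of a cyclohexenone and C–B to C–O oxidation, run in one flask with α-alkenylation of the boron enolate (new method).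
4. The enone ⇐ (1R,5R)-verbenone: vinyl conjugate addition sets the quaternary carbon, Lewis-acid cyclobutane fragmentation unveils the isopropenyl group, enol acetate dehydrogenation gives the enone.
5. Ring order: no ring is formed; the cyclohexane is the six-membered ring of verbenone and its cyclobutane is cleaved.

Assumption: (1R,5R)-(+)-verbenone, 2-bromoacrolein diethyl acetal and 2-(hydroxymethyl)acrylic acid are taken as purchasable; positions are told by elemane locants (C10 quaternary carbon, C9 methylene, C8 ester carbinol, C7 carrying the C11(=C13)–C12 acrylic unit, C6 free carbinol, C5 carrying the C4(=C3)–C15 propenyl unit).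

**Route**

Step 1
Reactants: 1 (1R,5R)-(+)-verbenone; 2 vinylmagnesium bromide
Product: 3 (1R,4S,5S)-4-ethenyl-4,6,6-trimethylbicyclo[3.1.1]heptan-2-one
Conditions: CH2=CHMgBr (1.5 equiv), CuBr·SMe2 (10 mol %), THF, −40 to 0 °C; then 1 M HCl
Reagents that add atoms: vinylmagnesium bromide (compound 2), C=C[Mg]Br
Why: Copper-catalysed conjugate addition of the vinyl Grignard reagent; the cuprate attacks C10 from the face opposite the gem-dimethyl bridge, so vinyl ends up trans and methyl cis to the carbon that becomes the C5 isopropenyl group.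

Step 2
Reactants: 3 (1R,4S,5S)-4-ethenyl-4,6,6-trimethylbicyclo[3.1.1]heptan-2-one
Product: 4 (4S,5S)-5-ethenyl-5-methyl-4-(prop-1-en-2-yl)cyclohex-1-en-1-yl acetate
Conditions: Ac2O, BF3·OEt2, Zn(OAc)2, 0 to 23 °C
Reagents that add atoms: acetic anhydride, CC(=O)OC(C)=O
Why: Lewis-acid cyclobutane fragmentation (heterolysis of the strained bond between the ketone α-carbon and the gem-dimethyl carbon): the tertiary cation loses a methyl proton to give the isopropenyl group and the enol is trapped regiospecifically as the C7=C8 enol acetate, with C5 and C10 untouched.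

Step 3
Reactants: 4 (4S,5S)-5-ethenyl-5-methyl-4-(prop-1-en-2-yl)cyclohex-1-en-1-yl acetate
Product: 5 (4S,5S)-5-ethenyl-5-methyl-4-(prop-1-en-2-yl)cyclohex-2-en-1-one
Conditions: Pd(OAc)2 (5 mol %), dppe (5 mol %), Bu3SnOMe (20 mol %), allyl methyl carbonate (2 equiv), MeCN, 80 °C
Reagents that add atoms: none
Why: Tsuji palladium/tin dehydrogenation of an enol acetate (tin enolate, allylpalladium enolate, β-hydride elimination; a Saegusa-type desaturation): only the C6 hydrogens are β to palladium, so the C6=C7 enone forms and no stereocentre is touched.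

Step 4
Reactants: 5 (4S,5S)-5-ethenyl-5-methyl-4-(prop-1-en-2-yl)cyclohex-2-en-1-one; 6 2-bromo-3,3-diethoxyprop-1-ene
Product: 9 (2S,3R,4S,5S)-2-(3,3-diethoxyprop-1-en-2-yl)-5-ethenyl-3-hydroxy-5-methyl-4-(prop-1-en-2-yl)cyclohexan-1-one, via O-boryl enolate 7 (not isolated), via boryl ketone 8 (not isolated)
Conditions: (IPr)CuCl (5 mol %; IPr = 1,3-bis(2,6-diisopropylphenyl)imidazol-2-ylidene), NaOtBu (5 mol %), B2pin2 (1.1 equiv), THF, 0 °C; then 6 (1.3 equiv), Pd[P(tBu)3]2 (5 mol %), CsF (2 equiv), 40 °C; then 30% H2O2, K2CO3 (0.2 equiv), THF/H2O, 0 °C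
Reagents that add atoms: 2-bromo-3,3-diethoxyprop-1-ene (compound 6), C=C(Br)C(OCC)OCC; hydrogen peroxide, OO
Why: Proposed new method: a one-flask anti-selective β-oxy-α-alkenylation of a cyclic enone (closest known reactions: copper-catalysed conjugate borylation of enones with aldol trapping of the boron enolate, copper/palladium aryl- and alkenylboration of alkenes, and palladium-catalysed α-alkenylation of ketone, silyl and tin enolates) — the (IPr)Cu–Bpin species adds to C6 from the face opposite the cis-disposed C5 isopropenyl and C10 methyl groups, B2pin2 turns the copper enolate over to O-boryl enolate 7 without a proton source, fluoride lets 7 transmetalate to the alkenylpalladium bromide formed from 6 and zerovalent palladium, reductive elimination makes the C7–C11 bond of 8, and peroxide oxidation of C–B with retention forms the C6–O bond; C7 is epimerisable under the carbonate and settles equatorial, trans to the C6 substituent.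

Step 5
Reactants: 9 (2S,3R,4S,5S)-2-(3,3-diethoxyprop-1-en-2-yl)-5-ethenyl-3-hydroxy-5-methyl-4-(prop-1-en-2-yl)cyclohexan-1-one
Product: 10 (1S,2R,3R,4S,5S)-2-(3,3-diethoxyprop-1-en-2-yl)-5-ethenyl-5-methyl-4-(prop-1-en-2-yl)cyclohexane-1,3-diol
Conditions: SmI2 (2.5 equiv), THF/H2O, 0 °C
Reagents that add atoms: none
Why: Single-electron ketyl reduction under dissolving-metal-type thermodynamic control: an axial C8–O would be 1,3-diaxial to the C10 methyl group, so the O–samarium group settles equatorial and protonation gives the equatorial C8 carbinol cis to C6–OH (hydride reagents attack from the open equatorial side and would give the other epimer).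

Step 6
Reactants: 11 2-(hydroxymethyl)prop-2-enoic acid
Product: 13 2-{[(tert-butyldimethylsilyl)oxy]methyl}prop-2-enoic acid, via silyl ester 12 (not isolated)
Conditions: TBSCl (2.2 equiv), imidazole (4.4 equiv), DMF, 23 °C; then MeOH/H2O, K2CO3 (10 mol %), 0 °C; pH 5 work-up
Reagents that add atoms: tert-butyldimethylsilyl chloride, CC(C)(C)[Si](C)(C)Cl
Why: Silylation of hydroxyl and carboxyl groups followed by selective solvolysis of the labile silyl ester; no stereocentre is involved.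

Step 7
Reactants: 10 (1S,2R,3R,4S,5S)-2-(3,3-diethoxyprop-1-en-2-yl)-5-ethenyl-5-methyl-4-(prop-1-en-2-yl)cyclohexane-1,3-diol; 13 2-{[(tert-butyldimethylsilyl)oxy]methyl}prop-2-enoic acid
Product: 15 (1S,2S,3R,4S,5S)-2-(3,3-diethoxyprop-1-en-2-yl)-5-ethenyl-3-hydroxy-5-methyl-4-(prop-1-en-2-yl)cyclohexyl 2-{[(tert-butyldimethylsilyl)oxy]methyl}prop-2-enoate, via mixed anhydride 14 (not isolated)
Conditions: 13 (1.05 equiv), 2,4,6-trichlorobenzoyl chloride, Et3N, toluene, 23 °C; then 10, DMAP (0.2 equiv), 0 °C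
Reagents that add atoms: acid 13, C=C(CO[Si](C)(C)C(C)(C)C)C(=O)O
Why: Yamaguchi esterification via the mixed anhydride; the C8 carbinol has one branched neighbour and acylates much faster than the C6 carbinol flanked by two branched carbons, so the ester C–O bond forms at C8 without protecting C6–OH.

Step 8
Reactants: 15 (1S,2S,3R,4S,5S)-2-(3,3-diethoxyprop-1-en-2-yl)-5-ethenyl-3-hydroxy-5-methyl-4-(prop-1-en-2-yl)cyclohexyl 2-{[(tert-butyldimethylsilyl)oxy]methyl}prop-2-enoate
Product: 16 (1S,2S,3R,4S,5S)-5-ethenyl-3-hydroxy-5-methyl-2-(3-oxoprop-1-en-2-yl)-4-(prop-1-en-2-yl)cyclohexyl 2-(hydroxymethyl)prop-2-enoate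
Conditions: 1 M HCl, THF, 23 °C
Reagents that add atoms: water, O
Why: Acid hydrolysis of the diethyl acetal and of the primary silyl ether in one operation; the ester and the ring stereocentres are inert to dilute acid at room temperature.

Step 9
Reactants: 16 (1S,2S,3R,4S,5S)-5-ethenyl-3-hydroxy-5-methyl-2-(3-oxoprop-1-en-2-yl)-4-(prop-1-en-2-yl)cyclohexyl 2-(hydroxymethyl)prop-2-enoate
Product: 17 (1S,2S,3R,4R,5S)-5-ethenyl-3-hydroxy-4-(3-hydroxyprop-1-en-2-yl)-5-methyl-2-(3-oxoprop-1-en-2-yl)cyclohexyl 2-(hydroxymethyl)prop-2-enoate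
Conditions: SeO2 (30 mol %), tBuOOH (3 equiv), CH2Cl2, 23 °C
Reagents that add atoms: tert-butyl hydroperoxide (oxygen relayed by SeO2), CC(C)(C)OO
Why: Selenium dioxide allylic hydroxylation (ene reaction then [2,3]-sigmatropic shift): the C4 isopropenyl group is the only electron-rich alkene with accessible allylic hydrogens (the vinyl group has none and the acrylic alkenes are electron-poor), so C15–OH forms, and any over-oxidation of the C12 aldehyde gives the target acid itself.

Step 10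
Reactants: 17 (1S,2S,3R,4R,5S)-5-ethenyl-3-hydroxy-4-(3-hydroxyprop-1-en-2-yl)-5-methyl-2-(3-oxoprop-1-en-2-yl)cyclohexyl 2-(hydroxymethyl)prop-2-enoate
Product: 18 (1S,2S,3R,4R,5S)-2-(1-carboxyethenyl)-5-ethenyl-3-hydroxy-4-(3-hydroxyprop-1-en-2-yl)-5-methylcyclohexyl 2-(hydroxymethyl)prop-2-enoate (CNP0509685.1)
Conditions: NaClO2, NaH2PO4, 2-methyl-2-butene, tBuOH/H2O, 0 to 23 °C
Reagents that add atoms: sodium chlorite, [Na+].[O-]Cl=O
Why: Pinnick oxidation of the enal to the acrylic acid with 2-methyl-2-butene as hypochlorite scavenger; alcohols, alkenes and the ester are untouched, and the buffered cold work-up avoids lactonisation of the γ-hydroxy acid.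

**Compound list**
1 | (1R,5R)-(+)-verbenone, (1R,5R)-4,6,6-trimethylbicyclo[3.1.1]hept-3-en-2-one | O=C1C=C(C)[C@H]2C[C@@H]1C2(C)C | starting material
2 | vinylmagnesium bromide | C=C[Mg]Br | starting material
3 | (1R,4S,5S)-4-ethenyl-4,6,6-trimethylbicyclo[3.1.1]heptan-2-one (vinyl anti to the gem-dimethyl bridge) | O=C1C[C@@](C)(C=C)[C@H]2C[C@@H]1C2(C)C | intermediate
4 | (4S,5S)-5-ethenyl-5-methyl-4-(prop-1-en-2-yl)cyclohex-1-en-1-yl acetate | C=C[C@]1(C)CC(OC(C)=O)=CC[C@H]1C(C)=C | intermediate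
5 | (4S,5S)-5-ethenyl-5-methyl-4-(prop-1-en-2-yl)cyclohex-2-en-1-one | C=C[C@]1(C)CC(=O)C=C[C@H]1C(C)=C | intermediate
6 | 2-bromo-3,3-diethoxyprop-1-ene (2-bromoacrolein diethyl acetal) | C=C(Br)C(OCC)OCC | starting material
7 | O-pinacolboryl enolate of (3S,4S,5S)-5-ethenyl-5-methyl-4-(prop-1-en-2-yl)-3-(4,4,5,5-tetramethyl-1,3,2-dioxaborolan-2-yl)cyclohexan-1-one (C6 boryl trans to C5 isopropenyl) | C=C[C@]1(C)CC(OB2OC(C)(C)C(C)(C)O2)=C[C@H](B3OC(C)(C)C(C)(C)O3)[C@H]1C(C)=C | intermediate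
8 | (2R,3R,4S,5S)-2-(3,3-diethoxyprop-1-en-2-yl)-5-ethenyl-5-methyl-4-(prop-1-en-2-yl)-3-(4,4,5,5-tetramethyl-1,3,2-dioxaborolan-2-yl)cyclohexan-1-one | C=C[C@]1(C)CC(=O)[C@@H](C(=C)C(OCC)OCC)[C@H](B2OC(C)(C)C(C)(C)O2)[C@H]1C(C)=C | intermediate
9 | (2S,3R,4S,5S)-2-(3,3-diethoxyprop-1-en-2-yl)-5-ethenyl-3-hydroxy-5-methyl-4-(prop-1-en-2-yl)cyclohexan-1-one | C=C[C@]1(C)CC(=O)[C@@H](C(=C)C(OCC)OCC)[C@H](O)[C@H]1C(C)=C | intermediate
10 | (1S,2R,3R,4S,5S)-2-(3,3-diethoxyprop-1-en-2-yl)-5-ethenyl-5-methyl-4-(prop-1-en-2-yl)cyclohexane-1,3-diol | C=C[C@]1(C)C[C@H](O)[C@@H](C(=C)C(OCC)OCC)[C@H](O)[C@H]1C(C)=C | intermediate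
11 | 2-(hydroxymethyl)prop-2-enoic acid | C=C(CO)C(=O)O | starting material
12 | tert-butyldimethylsilyl 2-{[(tert-butyldimethylsilyl)oxy]methyl}prop-2-enoate | C=C(CO[Si](C)(C)C(C)(C)C)C(=O)O[Si](C)(C)C(C)(C)C | intermediate
13 | 2-{[(tert-butyldimethylsilyl)oxy]methyl}prop-2-enoic acid | C=C(CO[Si](C)(C)C(C)(C)C)C(=O)O | intermediate
14 | 2-{[(tert-butyldimethylsilyl)oxy]methyl}prop-2-enoic 2,4,6-trichlorobenzoic anhydride | C=C(CO[Si](C)(C)C(C)(C)C)C(=O)OC(=O)c1c(Cl)cc(Cl)cc1Cl | intermediate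
15 | (1S,2S,3R,4S,5S)-2-(3,3-diethoxyprop-1-en-2-yl)-5-ethenyl-3-hydroxy-5-methyl-4-(prop-1-en-2-yl)cyclohexyl 2-{[(tert-butyldimethylsilyl)oxy]methyl}prop-2-enoate | C=C[C@]1(C)C[C@H](OC(=O)C(=C)CO[Si](C)(C)C(C)(C)C)[C@@H](C(=C)C(OCC)OCC)[C@H](O)[C@H]1C(C)=C | intermediate
16 | (1S,2S,3R,4S,5S)-5-ethenyl-3-hydroxy-5-methyl-2-(3-oxoprop-1-en-2-yl)-4-(prop-1-en-2-yl)cyclohexyl 2-(hydroxymethyl)prop-2-enoate | C=C[C@]1(C)C[C@H](OC(=O)C(=C)CO)[C@@H](C(=C)C=O)[C@H](O)[C@H]1C(C)=C | intermediate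
17 | (1S,2S,3R,4R,5S)-5-ethenyl-3-hydroxy-4-(3-hydroxyprop-1-en-2-yl)-5-methyl-2-(3-oxoprop-1-en-2-yl)cyclohexyl 2-(hydroxymethyl)prop-2-enoate | C=C[C@]1(C)C[C@H](OC(=O)C(=C)CO)[C@@H](C(=C)C=O)[C@H](O)[C@H]1C(=C)CO | intermediate
18 | (1S,2S,3R,4R,5S)-2-(1-carboxyethenyl)-5-ethenyl-3-hydroxy-4-(3-hydroxyprop-1-en-2-yl)-5-methylcyclohexyl 2-(hydroxymethyl)prop-2-enoate (CNP0509685.1) | C=C[C@]1(C)C[C@H](OC(=O)C(=C)CO)[C@@H](C(=C)C(=O)O)[C@H](O)[C@H]1C(=C)CO | target

**Step count and risks**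
Total step count: 10. Longest linear sequence: 9 steps (steps 1–5 and 7–10; step 6 is a one-step side branch).

Most likely to fail, first: step 4, the new one-flask borylation/alkenylation/oxidation. The boron enolate may transmetalate poorly, protodeborylate, or the base may move the C5 stereocentre through the dienolate. The fallback uses known chemistry and sets out from 5 and 6. Iodination of 5 (I2, pyridine, CH2Cl2) gives (4S,5S)-5-ethenyl-2-iodo-5-methyl-4-(prop-1-en-2-yl)cyclohex-2-en-1-one F1. Miyaura borylation of 6 (B2pin2, PdCl2(PPh3)2, PPh3, KOPh, toluene, 50 °C) gives the alkenyl pinacol boronate F2. Suzuki coupling of F1 and F2 (PdCl2(dppf), K3PO4, THF/H2O) gives the cross-conjugated dienone F3. Copper-catalysed conjugate borylation of F3 (CuCl, Xantphos, NaOtBu, B2pin2, MeOH, THF) comes back to the route at 8, which is oxidised to 9 by the peroxide stage of step 4.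

Second: step 5, the configuration of the C8 carbinol. The ketyl reduction may give an epimer mixture or attack the allylic acetal. The fallback sets out from 9: LiBH(sBu)3 in THF at −78 °C delivers hydride from the open equatorial side and gives cleanly the axial C8 carbinol F4. A ruthenium-catalysed redox epimerisation of the secondary alcohol (Ru(CO)2Cl(η5-C5Ph5) 5 mol %, KOtBu 5 mol %, toluene, 50 °C) then equilibrates it to the all-equatorial diol, so the fallback comes back at 10.

Third: step 9, the late allylic C–H hydroxylation. It may over-oxidise C15 to the aldehyde or stall on the polar substrate. The fallback sets out from 16: ene-type chlorination with hypochlorous acid (Ca(OCl)2, CO2, CH2Cl2/H2O, 0 °C) gives the allylic chloride F5, and silver-assisted solvolysis of its symmetrical allyl system (AgBF4, acetone/H2O, 23 °C) comes back to the route at 17.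

**Further compounds**
F1 | step 4 | (4S,5S)-5-ethenyl-2-iodo-5-methyl-4-(prop-1-en-2-yl)cyclohex-2-en-1-one | C=C[C@]1(C)CC(=O)C(I)=C[C@H]1C(C)=C
F2 | step 4 | 2-(3,3-diethoxyprop-1-en-2-yl)-4,4,5,5-tetramethyl-1,3,2-dioxaborolane | C=C(B1OC(C)(C)C(C)(C)O1)C(OCC)OCC
F3 | step 4 | (4S,5S)-2-(3,3-diethoxyprop-1-en-2-yl)-5-ethenyl-5-methyl-4-(prop-1-en-2-yl)cyclohex-2-en-1-one | C=C[C@]1(C)CC(=O)C(C(=C)C(OCC)OCC)=C[C@H]1C(C)=C
F4 | step 5 | (1R,2R,3R,4S,5S)-2-(3,3-diethoxyprop-1-en-2-yl)-5-ethenyl-5-methyl-4-(prop-1-en-2-yl)cyclohexane-1,3-diol | C=C[C@]1(C)C[C@@H](O)[C@@H](C(=C)C(OCC)OCC)[C@H](O)[C@H]1C(C)=C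
F5 | step 9 | (1S,2S,3R,4R,5S)-4-(3-chloroprop-1-en-2-yl)-5-ethenyl-3-hydroxy-5-methyl-2-(3-oxoprop-1-en-2-yl)cyclohexyl 2-(hydroxymethyl)prop-2-enoate | C=C[C@]1(C)C[C@H](OC(=O)C(=C)CO)[C@@H](C(=C)C=O)[C@H](O)[C@H]1C(=C)CCl
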